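The earlier runs and the new flask come from a simulation from invented constants; the scatter is artificial.

- In a one-step world, with Q turning L and Z into G and Z in excess, [L] falls like a capacitor discharging: the step is pseudo-first-order, with a time constant independent of [L].

| flask | L | Z | Q | time |
|---|---|---|---|---|
| spring | 0.150 M | 0.450 M | 0.0120 M |  |
| dawn | 0.150 M | 0.450 M | 0.0240 M |  |
| winter | 0.300 M | 0.450 M | 0.0120 M |  |
| dusk | 0.150 M | 0.900 M | 0.0120 M |  |
| midnight | 0.0500 M | 0.450 M | 0.00600 M | 7.9 min |

| spring run: time / min | spring run: [G] / M | dawn run: time / min | dawn run: [G] / M | winter run: time / min | winter run: [G] / M | dusk run: time / min | dusk run: [G] / M |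
|---|---|---|---|---|---|---|---|
| 0.32 | 0.0073 | 0.32 | 0.0148 | 0.32 | 0.0120 | 0.32 | 0.0148 |
| 0.60 | 0.0131 | 0.60 | 0.0250 | 0.60 | 0.0184 | 0.60 | 0.0257 |
| 1.1 | 0.0227 | 1.1 | 0.0421 | 1.1 | 0.0358 | 1.1 | 0.0452 |
| 2.2 | 0.0434 | 2.2 | 0.0767 | 2.2 | 0.0669 | 2.2 | 0.0810 |
| 4.1 | 0.0758 | 4.1 | 0.1144 | 4.1 | 0.1152 | 4.1 | 0.1231 |
| 7.9 | 0.1167 | 7.9 | 0.1431 | 7.9 | 0.1885 | 7.9 | 0.1482 |

(readings scatter by 0.001 M)

- Overall: L + Z -> G, with Q as catalyst.
- Constant volume, constant temperature.
- A reading of a species includes what of it is bound.
- An order is taken over about fifteen percent of the charge, up and down.

* order of the initial rate in [Z], near the charge of the spring run, the rate being that where two percent of its L are G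
* order of the initial rate in [L], near the charge of the spring run, the rate being that where two percent of its L are G (one fixed amount of G, the same in the runs compared)
* G in the midnight run at 7.9 min, as a share of the L charged

- At its 1.1 min reading, the spring run gives 6.70 min for the emptying time, the time of a reading divided by the logarithm of the L charged over the L not yet turned to G. We carry this quantity from flask to flask.
- Main step only: the dawn run, with twice the [Q], reads 3.34 min, half of spring. The dusk run, with twice the [Z], reads 3.07 min, half of spring, which puts the order in [Z] at 1.13 as a reading. The midnight run has spring's [Z] and half its [Q], so we expect 13.4 min and 44.5 % of its L as G at 7.9 min.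
- Add a dependence on [L]: the winter run, with twice the L, reads 8.66 min, longer than spring. So the emptying time goes as [L] to the power 0.369, and the order in [L] reads 0.631, with the scatter of the readings in it. Midnight's smaller charge then shortens its emptying time to 8.94 min, which gives 58.7 %.
- Let the comparison drift: as [L] falls within the midnight run, its emptying time shortens along the same power, and integrating that gives 65.7 %.
- Then the rest: [Z] averages about 0.434 M over the midnight run, which lengthens the emptying time slightly, and our reckoning ends at 64.0 %. We add nothing for G, whose part these readings leave unclear.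
- The forecast gives 0.97 (0.85 to 1.08) for the order in [Z], 0.65 (0.42 to 0.88) for the order in [L], and 67 % (58 % to 76 %) for midnight. It calls that last number “an envelope estimate”; it comes from a curve in L rather than our power, and it stands above our 64.0 %.
- The simulation gives 1.0 in [Z], 0.60 in [L], and 66.4 % for midnight, so the forecast held.

    Q + L + Z → G + Q (90.00 M⁻² min⁻¹)
    2 L ⇌ L2, settled at all times (25.40 M⁻¹)
    L + Z + G → 2 G (2.454 M⁻² min⁻¹)

- The midnight result means an emptying time of 7.25 min, shorter than the one-step 13.4 min. The association of two L to L2 is the main reason that it is not shorter still: without that association, the midnight run reaches 86.8 %, an emptying time of 3.90 min. In the spring run, the simulated times give an emptying time that shortens as [L] falls, from 6.43 min at a quarter of the L turned to 5.99 min at half.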